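**Late readings.** At late times the readings of both earlier runs flatten. The noon run ends with intermediate C at 48.4% and target at 44.0%, the summer run with 67.8% and 25.0%, and starting material stands at 0.5% and 0%. So I reckon with two quantities: the pool P, intermediate C plus target, and the split S, target over intermediate C at late times, read as an equilibrium ratio (thermodynamic control). Intermediate C is then P divided by one plus S.

all flasks: starting material 0.050 M
- noon: protic impurity 0.017 M; temperature 52 °C; run made earlier
- summer: protic impurity 0.038 M; temperature 80 °C; run made earlier
- Monday's: protic impurity 0.0250 M; temperature 40 °C; time 25 min
- Friday's: protic impurity 0.0250 M; temperature 65 °C; time 25 min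
- Thursday's: protic impurity 0.0250 M; temperature 90 °C; time 25 min

noon run (percent of the starting material charged)

| time / min | intermediate A / % | starting material / % | intermediate C / % | target / % | intermediate B / % |
|---|---|---|---|---|---|
| 0.667 | 19.3 | 27.0 | 14.7 | 6.8 | 28.4 |
| 2.00 | 8.8 | 8.3 | 36.4 | 30.4 | 9.1 |
| 4.00 | 2.2 | 1.5 | 46.4 | 41.0 | 1.1 |
| 6.00 | 0.2 | 0 | 48.1 | 43.3 | 0 |
| 8.00 | 0.4 | 0.5 | 48.4 | 44.0 | 0.2 |

summer run (percent of the starting material charged)

| time / s | intermediate A / % | starting material / % | intermediate C / % | target / % | intermediate B / % |
|---|---|---|---|---|---|
| 12.0 | 5.7 | 9.6 | 32.8 | 11.4 | 34.7 |
| 20.0 | 4.2 | 5.7 | 47.2 | 16.4 | 20.4 |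
| 30.0 | 1.4 | 2.7 | 57.2 | 20.6 | 10.9 |
| 60.0 | 0.5 | 0.3 | 66.7 | 23.7 | 2.2 |
| 120 | 0.2 | 0 | 67.8 | 25.0 | 0 |

(each reading ± 0.3 percentage points)

- which of these there is most of at the end, counted by the starting material in it, Monday's (target / starting material / intermediate C / intermediate B / intermediate A)
- which of these there is most of at the end, counted by the starting material in it, Friday's (target / starting material / intermediate C / intermediate B / intermediate A)
- which of these there is most of at the end, counted by the starting material in it, Thursday's (target / starting material / intermediate C / intermediate B / intermediate A)
- how much there is at the end of the one of these that leads, in percent of the starting material charged: Monday's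
- how much there is at the end of the one of these that leads, in percent of the starting material charged: Friday's
- how much there is at the end of the one of these that leads, in percent of the starting material charged: Thursday's

- steps under discussion: intermediate C <-> target; intermediate A -> intermediate C; starting material <-> intermediate B; starting material + protic impurity -> quenched substrate; starting material -> intermediate A

**The heat.** S reads 0.909 at 52 °C and 0.369 at 80 °C. From these I take the heat of the split, the gas constant times the rise of ln S per unit of inverse temperature: 30.8 kJ/mol. It gives S as 1.41 on Monday's, 0.587 on Friday's and 0.276 on Thursday's. I expect target to lead on Monday's and intermediate C on the other two.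

**Friday's bracket.** Friday's 25 min is longer than the noon run's last reading at 8.00 min, and Friday's is warmer. Taking S as reckoned, with P at its full charge, Friday's intermediate C stands below 63.0%. With every impurity molecule quenching one of starting material, it stands above 31.5%. To tighten this, I take the part of the charge outside P at the last readings as quenched substrate, although that part also holds the last readings of intermediate A, starting material and intermediate B. The loss per unit of impurity reads higher in the noon run than in the summer run, and 65 °C lies between their temperatures. Scaled to Friday's charge, the two losses are 11.2% and 4.74%, so I put Friday's intermediate C between 56.0% and 60.0%.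

**The forecast.** It says target at 49.5% on Monday's, intermediate C at 58.3% on Friday's and intermediate C at 75.4% on Thursday's, holding that “Twenty-five minutes therefore suffices for completion and equilibrium”. Its Friday's value is above my lower bound and below my upper one.

**The result.** Monday's ends with target at 49.1%, Friday's with intermediate C at 58.5%, inside the bracket, and Thursday's with intermediate C at 75.8%. As Friday's flask stands at 25.0 min, its slowest mode has a half-life of 0.376 min, far shorter than 25 min, and at 250 min Friday's intermediate C stands at 58.5%. With the pool Friday's actually holds, 92.5%, the heat gives intermediate C as 58.3%.

    intermediate C ⇌ target (K = 1.40, k = 0.0152 /s, Ea = 81.0 kJ/mol, ΔH = −31.0 kJ/mol)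
    intermediate A → intermediate C (k = 0.0112 /s, Ea = 87.0 kJ/mol)
    starting material ⇌ intermediate B (K = 0.600, k = 0.188 /s, Ea = 81.0 kJ/mol, ΔH = 39.0 kJ/mol)
    starting material + protic impurity → quenched substrate (k = 0.0828 /M/s, Ea = 44.0 kJ/mol)
    starting material → intermediate A (k = 0.00921 /s, Ea = 77.0 kJ/mol)
    (constants at 40 °C)

**A colder neighbour.** For a flask like Friday's kept at 40 °C, the heat gives S as 1.41, so I expect target to lead, and if the loss there is at least the noon run's scaled loss, I put intermediate C below 36.9%. The computed flask has target leading, with intermediate C at 35.1%.

Readings and results are calculated with constants of no real substance; noise was put on by code.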